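The cyclobutane carries its oxygenated carbon C1, the one bonded to the ring system, next to the quaternary CMe2 carbon C2. The C1–C4 bond is therefore cut back to an aryl tert-pentyl ketone in which C1 is the carbonyl carbon and C4 the terminal methyl, γ to it. Irradiating that ketone as a crystalline salt with an enantiopure amine should close the four-membered ring, form the C1–C4 bond and set the only stereocentre (R) in one operation. The precursor is a 3-acyloxyphenyl ketone whose hemisuccinate arm holds the ammonium carboxylate and whose phenolic oxygen later becomes a quinone oxygen. Ring A of the naphthazarin is then annulated onto the derived benzoquinone by a Diels–Alder reaction.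

Key step: step 5

Assumption on the chemistry: the sense of induction of a chiral salt crystal cannot be predicted, so the amine is defined as the enantiomer giving the (R)-carbinol; the mirror-image crystals from its two enantiomers must give mirror-image products.
Further remark: 2,5-bis(trimethylsilyloxy)furan is taken as a purchased reagent, and the target is written as the naphthazarin tautomer with the side chain on the quinonoid ring.

Step 1
Reactants: 1 2-chloro-2-methylbutane; 2 3-methoxybenzoyl chloride
Product: 4 1-(3-methoxyphenyl)-2,2-dimethylbutan-1-one, via tert-pentylmagnesium chloride 3 (not isolated)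
Conditions: 1, Mg, Et2O, reflux; then added to 2, CuCl (5 mol%), THF, −10 °C
Reagents that add atoms: none
Why: Copper-catalysed acylation of a tertiary Grignard reagent by an aroyl chloride (Grignard ketone synthesis) stops at the hindered, non-enolisable ketone; no stereocentre is formed.

Step 2
Reactants: 4 1-(3-methoxyphenyl)-2,2-dimethylbutan-1-one
Product: 6 1-(3-hydroxyphenyl)-2,2-dimethylbutan-1-one, via dibromo[3-(2,2-dimethylbutanoyl)phenoxy]borane 5 (not isolated)
Conditions: BBr3, CH2Cl2, −78 → 0 °C; then H2O
Reagents that add atoms: none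
Why: Lewis-acid cleavage of an aryl methyl ether (BBr3 demethylation), to which the ketone with its quaternary α-carbon is inert.

Step 3
Reactants: 6 1-(3-hydroxyphenyl)-2,2-dimethylbutan-1-one; 7 succinic anhydride
Product: 8 4-[3-(2,2-dimethylbutanoyl)phenoxy]-4-oxobutanoic acid
Conditions: 4-(dimethylamino)pyridine (cat.), pyridine, 20 °C; cold dilute HCl work-up
Reagents that add atoms: none
Why: Ring-opening acylation of a phenol by a cyclic anhydride under nucleophilic catalysis gives the half ester only, and the cold acidic work-up keeps the acid un-ionised so that its carboxylate cannot expel the phenol again.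

Step 4
Reactants: 8 4-[3-(2,2-dimethylbutanoyl)phenoxy]-4-oxobutanoic acid; 9 1-phenylethylamine (the enantiomer that gives (R)-12 in step 5)
Product: 10 1-phenylethylammonium 4-[3-(2,2-dimethylbutanoyl)phenoxy]-4-oxobutanoate
Conditions: 9 (1.0 equiv), dry EtOAc, 0 °C; hexane, −20 °C, crystallisation
Reagents that add atoms: none
Why: Acid–base salt formation with an enantiopure amine guarantees a chiral space group, and dry, cold, prompt crystallisation keeps aminolysis and carboxylate-assisted loss of the aryl ester in check.

Step 5
Reactants: 10 1-phenylethylammonium 4-[3-(2,2-dimethylbutanoyl)phenoxy]-4-oxobutanoate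
Product: 12 4-{3-[(1R)-1-hydroxy-2,2-dimethylcyclobutyl]phenoxy}-4-oxobutanoic acid, via cyclobutanol ammonium salt 11 (not isolated)
Conditions: hν (medium-pressure Hg lamp, Pyrex, λ > 290 nm), crystals suspended in hexane, N2, −20 °C; then EtOAc, cold 1 M HCl
Reagents that add atoms: none
Why: Light absorbed by the aryl ketone gives its n,π* triplet, whose oxygen takes a hydrogen from the terminal methyl through a six-membered transition state, and the 1-hydroxy-1,4-biradical then couples at its two radical carbons. The closest known reaction type is the Norrish–Yang photocyclisation of α,α-dialkyl aryl ketones, run in the solid state on a carboxylate salt of an enantiopure amine. The cyclobutane is closed by intramolecular radical–radical recombination between the ketyl carbon and the γ-carbon, not by a polar ring closure. The carbinol stereocentre is governed by the crystal: the enantiopure cation enforces a chiral space group in which the ketone is frozen as one twisted conformer with the methyl group over one carbonyl face, and least-motion closure in the lattice cavity keeps that face. The step needs γ-abstraction and coupling to beat α-cleavage and biradical fragmentation, and needs one enantiotopic face; the α gem-dimethyl group disfavours the fragmentation geometry, the lattice cage lets acyl–alkyl radical pairs recombine to ketone, the meta ester neither pushes a π,π* state below the reactive one nor offers an abstractable hydrogen, and the Pyrex cut-off spares the aryl ester from photo-Fries rearrangement.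

Step 6
Reactants: 12 4-{3-[(1R)-1-hydroxy-2,2-dimethylcyclobutyl]phenoxy}-4-oxobutanoic acid
Product: 13 3-[(1R)-1-hydroxy-2,2-dimethylcyclobutyl]phenol
Conditions: K2CO3, MeOH, 0 °C
Reagents that add atoms: none
Why: Base-mediated methanolysis (transesterification) of the activated aryl ester, helped by the neighbouring carboxylate, frees the phenol without touching the tertiary cyclobutanol or its stereocentre.

Step 7
Reactants: 13 3-[(1R)-1-hydroxy-2,2-dimethylcyclobutyl]phenol
Product: 14 (1R)-1-{3-[(tert-butyldimethylsilyl)oxy]phenyl}-2,2-dimethylcyclobutan-1-ol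
Conditions: TBSCl, imidazole, DMF, 0 °C → rt
Reagents that add atoms: tert-butyldimethylsilyl chloride, CC(C)(C)[Si](C)(C)Cl
Why: Imidazole-promoted silylation of a phenol (silyl ether protection) is selective because the crowded tertiary alcohol does not react with the bulky silyl chloride.

Step 8
Reactants: 15 angelic acid (two molecules per molecule of anhydride)
Product: 16 angelic anhydride [(2Z)-2-methylbut-2-enoic anhydride]
Conditions: N,N'-dicyclohexylcarbodiimide (0.5 equiv per acid), CH2Cl2, 0 °C → rt; filtration
Reagents that add atoms: angelic acid (the second molecule of 15, which supplies the second acyl group), C/C=C(/C)C(=O)O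
Why: Carbodiimide dehydration of two molecules of a carboxylic acid to the symmetrical anhydride runs without base or nucleophilic catalyst, so the (Z) double bond should not isomerise.

Step 9
Reactants: 14 (1R)-1-{3-[(tert-butyldimethylsilyl)oxy]phenyl}-2,2-dimethylcyclobutan-1-ol; 16 angelic anhydride
Product: 18 (1R)-1-{3-[(tert-butyldimethylsilyl)oxy]phenyl}-2,2-dimethylcyclobutyl (2Z)-2-methylbut-2-enoate, via lithium alkoxide 17 (not isolated)
Conditions: LiN(SiMe3)2 (1.05 equiv), THF, −78 °C; then 16, −78 → 0 °C; NH4Cl (aq)
Reagents that add atoms: none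
Why: Acylation of a preformed tertiary lithium alkoxide by a carboxylic anhydride (nucleophilic acyl substitution) leaves the C–O bond of the stereocentre intact, so (R) is retained, and the near-stoichiometric non-nucleophilic base should leave the angelate geometry unchanged.

Step 10
Reactants: 18 (1R)-1-{3-[(tert-butyldimethylsilyl)oxy]phenyl}-2,2-dimethylcyclobutyl (2Z)-2-methylbut-2-enoate
Product: 19 (1R)-1-(3-hydroxyphenyl)-2,2-dimethylcyclobutyl (2Z)-2-methylbut-2-enoate
Conditions: Bu4NF, AcOH, THF, 0 °C
Reagents that add atoms: none
Why: Fluoride-induced desilylation of an aryl silyl ether, buffered by acetic acid, leaves the hindered tertiary ester and the (Z) double bond alone.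

Step 11
Reactants: 19 (1R)-1-(3-hydroxyphenyl)-2,2-dimethylcyclobutyl (2Z)-2-methylbut-2-enoate
Product: 20 (1R)-1-(3,6-dioxocyclohexa-1,4-dien-1-yl)-2,2-dimethylcyclobutyl (2Z)-2-methylbut-2-enoate
Conditions: (KSO3)2NO (2.2 equiv), KH2PO4 (aq), acetone, 0 °C → rt
Reagents that add atoms: potassium nitrosodisulfonate, [K+].[K+].[O]N(S(=O)(=O)[O-])S(=O)(=O)[O-]
Why: Teuber oxidation, in which the phenoxyl radical couples at its free para position with a second nitrosodisulfonate radical and the adduct collapses to the para-quinone; the new carbonyl lies next to the side chain, and ester and stereocentre are spectators.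

Step 12
Reactants: 20 (1R)-1-(3,6-dioxocyclohexa-1,4-dien-1-yl)-2,2-dimethylcyclobutyl (2Z)-2-methylbut-2-enoate; 21 2,5-bis(trimethylsilyloxy)furan
Product: 24 (1R)-1-(5,8-dihydroxy-1,4-dioxo-1,4-dihydronaphthalen-2-yl)-2,2-dimethylcyclobutyl (2Z)-2-methylbut-2-enoate (target), via oxygen-bridged bis(trimethylsilyloxy) cycloadduct 22 (not isolated), via 4a,8a-dihydronaphthalene-1,4,5,8-tetraone tautomer 23 (not isolated)
Conditions: CH2Cl2, −78 °C → rt; then 1 M HCl, THF, 0 °C
Reagents that add atoms: none
Why: Diels–Alder reaction of the electron-rich bis(silyloxy)furan at the unsubstituted double bond of the quinone, followed by acid-induced desilylation, opening of the oxygen bridge and double enolisation, gives the naphthazarin at the same oxidation level; the ring-fusion centres vanish and the cyclobutyl centre is remote.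

Compound list
1 | 2-chloro-2-methylbutane | CCC(C)(C)Cl | starting material
2 | 3-methoxybenzoyl chloride | COc1cccc(C(Cl)=O)c1 | starting material
3 | tert-pentylmagnesium chloride (2-methylbutan-2-ylmagnesium chloride) | CCC(C)(C)[Mg]Cl | intermediate (not isolated)
4 | 1-(3-methoxyphenyl)-2,2-dimethylbutan-1-one | CCC(C)(C)C(=O)c1cccc(OC)c1 | intermediate
5 | dibromo[3-(2,2-dimethylbutanoyl)phenoxy]borane | CCC(C)(C)C(=O)c1cccc(OB(Br)Br)c1 | intermediate (not isolated)
6 | 1-(3-hydroxyphenyl)-2,2-dimethylbutan-1-one | CCC(C)(C)C(=O)c1cccc(O)c1 | intermediate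
7 | succinic anhydride | O=C1CCC(=O)O1 | starting material
8 | 4-[3-(2,2-dimethylbutanoyl)phenoxy]-4-oxobutanoic acid | CCC(C)(C)C(=O)c1cccc(OC(=O)CCC(=O)O)c1 | intermediate
9 | 1-phenylethylamine (one enantiomer; configuration of the amine not encoded in the SMILES of 9–11) | CC(N)c1ccccc1 | starting material
10 | 1-phenylethylammonium 4-[3-(2,2-dimethylbutanoyl)phenoxy]-4-oxobutanoate | CCC(C)(C)C(=O)c1cccc(OC(=O)CCC(=O)[O-])c1.CC([NH3+])c1ccccc1 | intermediate
11 | 1-phenylethylammonium 4-{3-[(1R)-1-hydroxy-2,2-dimethylcyclobutyl]phenoxy}-4-oxobutanoate | O[C@]1(c2cccc(OC(=O)CCC(=O)[O-])c2)CCC1(C)C.CC([NH3+])c1ccccc1 | intermediate (not isolated)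
12 | 4-{3-[(1R)-1-hydroxy-2,2-dimethylcyclobutyl]phenoxy}-4-oxobutanoic acid | O[C@]1(c2cccc(OC(=O)CCC(=O)O)c2)CCC1(C)C | intermediate
13 | 3-[(1R)-1-hydroxy-2,2-dimethylcyclobutyl]phenol | O[C@]1(c2cccc(O)c2)CCC1(C)C | intermediate
14 | (1R)-1-{3-[(tert-butyldimethylsilyl)oxy]phenyl}-2,2-dimethylcyclobutan-1-ol | O[C@]1(c2cccc(O[Si](C)(C)C(C)(C)C)c2)CCC1(C)C | intermediate
15 | angelic acid [(2Z)-2-methylbut-2-enoic acid] | C/C=C(/C)C(=O)O | starting material
16 | angelic anhydride [(2Z)-2-methylbut-2-enoic anhydride] | C/C=C(/C)C(=O)OC(=O)/C(C)=C\C | intermediate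
17 | lithium (1R)-1-{3-[(tert-butyldimethylsilyl)oxy]phenyl}-2,2-dimethylcyclobutan-1-olate | [Li+].[O-][C@]1(c2cccc(O[Si](C)(C)C(C)(C)C)c2)CCC1(C)C | intermediate (not isolated)
18 | (1R)-1-{3-[(tert-butyldimethylsilyl)oxy]phenyl}-2,2-dimethylcyclobutyl (2Z)-2-methylbut-2-enoate | C/C=C(/C)C(=O)O[C@]1(c2cccc(O[Si](C)(C)C(C)(C)C)c2)CCC1(C)C | intermediate
19 | (1R)-1-(3-hydroxyphenyl)-2,2-dimethylcyclobutyl (2Z)-2-methylbut-2-enoate | C/C=C(/C)C(=O)O[C@]1(c2cccc(O)c2)CCC1(C)C | intermediate
20 | (1R)-1-(3,6-dioxocyclohexa-1,4-dien-1-yl)-2,2-dimethylcyclobutyl (2Z)-2-methylbut-2-enoate | C/C=C(/C)C(=O)O[C@]1(C2=CC(=O)C=CC2=O)CCC1(C)C | intermediate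
21 | 2,5-bis(trimethylsilyloxy)furan | C[Si](C)(C)Oc1ccc(O[Si](C)(C)C)o1 | starting material
22 | (1R)-1-[5,8-dioxo-1,4-bis(trimethylsilyloxy)-1,4,4a,5,8,8a-hexahydro-1,4-epoxynaphthalen-6-yl]-2,2-dimethylcyclobutyl (2Z)-2-methylbut-2-enoate, mixture of ring-fusion isomers | C/C=C(/C)C(=O)O[C@]1(C2=CC(=O)C3C(C2=O)C2(O[Si](C)(C)C)C=CC3(O[Si](C)(C)C)O2)CCC1(C)C | intermediate (not isolated)
23 | (1R)-2,2-dimethyl-1-(1,4,5,8-tetraoxo-1,4,4a,5,8,8a-hexahydronaphthalen-2-yl)cyclobutyl (2Z)-2-methylbut-2-enoate | C/C=C(/C)C(=O)O[C@]1(C2=CC(=O)C3C(C2=O)C(=O)C=CC3=O)CCC1(C)C | intermediate (not isolated)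
24 | (1R)-1-(5,8-dihydroxy-1,4-dioxo-1,4-dihydronaphthalen-2-yl)-2,2-dimethylcyclobutyl (2Z)-2-methylbut-2-enoate | C/C=C(/C)C(=O)O[C@]1(C2=CC(=O)c3c(O)ccc(O)c3C2=O)CCC1(C)C | target

Total step count: 12. Longest linear sequence: 11 (steps 1–7 and 9–12; step 8 is a one-step side branch that prepares the acyl donor).

Steps most likely to fail

1. Step 5. The lattice may discriminate the two carbonyl faces poorly, or the crystals may lose order as conversion rises (melting, debris from α-cleavage), so that enantiomeric purity erodes or the reaction stalls. Fallback: setting out from 8, irradiation in dilute degassed MeCN through Pyrex follows the same photocyclisation without lattice control and should give racemic 4-[3-(1-hydroxy-2,2-dimethylcyclobutyl)phenoxy]-4-oxobutanoic acid F1. Stereocontrol then comes from resolution instead of the crystal: the enantiomers are parted by preparative chromatography on a chiral stationary phase (the acid handle also allows classical resolution with an enantiopure amine). The unwanted 4-{3-[(1S)-1-hydroxy-2,2-dimethylcyclobutyl]phenoxy}-4-oxobutanoic acid F2 is set aside, and the (R)-acid is 12, where the route is rejoined.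

2. Step 11. The nitrosodisulfonate radical may couple at the unhindered ortho position instead of the para position that lies next to the quaternary carbinyl carbon, leading to an ortho-quinone, or the oxidation may be slow and run on to degradation. Fallback: setting out from 19, a polar two-electron oxidation with the trivalent iodine reagent PhI(OAc)2 (2 equiv) in MeCN/H2O at 0 °C replaces the radical coupling. Water, a small nucleophile, attacks the para carbon of the aryloxy-iodane, and the resulting (1R)-1-(2,5-dihydroxyphenyl)-2,2-dimethylcyclobutyl (2Z)-2-methylbut-2-enoate F3 is oxidised in the flask by the second equivalent, coming back to the route at 20.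

3. Step 9. Acyl transfer to the crowded tertiary alkoxide may be slow, and warming may then isomerise the acyl donor from (Z) to (E) through γ-deprotonation. Fallback: setting out from 14, the angelate is built by olefination instead of being transferred intact. The lithium alkoxide 17 is acylated with 2-[bis(2,2,2-trifluoroethoxy)phosphoryl]propanoyl chloride, an acyl donor far more electrophilic than the anhydride that may also react through the derived phosphonoketene, to give (1R)-1-{3-[(tert-butyldimethylsilyl)oxy]phenyl}-2,2-dimethylcyclobutyl 2-[bis(2,2,2-trifluoroethoxy)phosphoryl]propanoate F4. Still–Gennari olefination of F4 with acetaldehyde (KN(SiMe3)2, 18-crown-6, THF, −78 °C) should form the (Z)-trisubstituted double bond under kinetic control and comes back to the route at 18.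

Further compounds
F1 | step 5 | rac-4-[3-(1-hydroxy-2,2-dimethylcyclobutyl)phenoxy]-4-oxobutanoic acid | OC1(c2cccc(OC(=O)CCC(=O)O)c2)CCC1(C)C
F2 | step 5 | 4-{3-[(1S)-1-hydroxy-2,2-dimethylcyclobutyl]phenoxy}-4-oxobutanoic acid | O[C@@]1(c2cccc(OC(=O)CCC(=O)O)c2)CCC1(C)C
F3 | step 11 | (1R)-1-(2,5-dihydroxyphenyl)-2,2-dimethylcyclobutyl (2Z)-2-methylbut-2-enoate | C/C=C(/C)C(=O)O[C@]1(c2cc(O)ccc2O)CCC1(C)C
F4 | step 9 | (1R)-1-{3-[(tert-butyldimethylsilyl)oxy]phenyl}-2,2-dimethylcyclobutyl 2-[bis(2,2,2-trifluoroethoxy)phosphoryl]propanoate, both epimers at the phosphonate carbon | CC(C(=O)O[C@]1(c2cccc(O[Si](C)(C)C(C)(C)C)c2)CCC1(C)C)P(=O)(OCC(F)(F)F)OCC(F)(F)F
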